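**Retrosynthetic overview**

1. Last bond: the C8 ester, by Steglich acylation of the C8 alcohol with (2E)-2-(acetoxymethyl)but-2-enoic acid (made by a Morita–Baylis–Hillman / acetate-transposition sequence).
2. Key disconnection: the furan-3(2H)-one ring (O, C3, C2, C1, C10) is an α-hydroxy ketone C10(O)–C1(=O) whose oxygen has added to C3 of a C2≡C3 ynone. Opening O–C3 (retro-oxa-Michael) and C1–C10 (retro-benzoin) removes the furanone and the ten-membered carbocycle at once, leaving an open-chain C1 ynal / C10 methyl ketone on the trans α-methylene-γ-butyrolactone. The (Z)-C4=C5 enyne and the trans-lactone hold these two carbonyl carbons of like polarity within reach.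
3. Keto-ynal: C3–C4 by Sonogashira coupling of a (Z)-vinyl iodide with propynal diethyl acetal; C7–C8 (with the C7 and C8 stereocentres) by CrCl2-mediated allylation of masked 3-oxobutanal with a 3-(bromomethyl)butenolide.
4. Butenolide: ring-closing metathesis of a 2-(bromomethyl)acrylate ester; its C6 stereocentre comes from a catalytic asymmetric vinylzinc addition to (Z)-3-iodobut-2-enal.
5. Ring order: lactone ring first (butenolide, then methylene lactone); then the ten-membered ring and the furanone ring together in the key step.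

Key step: step 11

Remark: positions are given in germacrane numbering (C1 furanone ketone, C2=C3 enol ether, C4=C5 alkene, C6 lactone carbinol, C7, C8 ester carbinol, C9, C10 quaternary ether carbon, C11–C13 methylene lactone, C14 and C15 the methyls on C10 and C4).
Remark: divinylzinc is assumed to be at hand as a salt-free stock solution, prepared beforehand from vinylmagnesium bromide and ZnCl2.

**Route**

Step 1
Reactants: 1 but-2-yn-1-ol
Product: 3 (2Z)-3-iodobut-2-en-1-ol, via sodium alkenylalanate 2 (not isolated)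
Conditions: NaAlH2(OCH2CH2OMe)2 (Red-Al), THF, 0 °C to rt; then I2, THF, −78 to 0 °C
Reagents that add atoms: iodine, II
Why: alkoxide-directed trans-hydroalumination of the propargylic alcohol places aluminium on C3 cis to the carbinol carbon, and iodinolysis with retention should give the (Z)-vinyl iodide (hydroalumination–iodination).

Step 2
Reactants: 3 (2Z)-3-iodobut-2-en-1-ol
Product: 4 (2Z)-3-iodobut-2-enal
Conditions: MnO2, CH2Cl2, rt, dark
Reagents that add atoms: none
Why: allylic oxidation with activated MnO2 is neutral and mild, so the (Z)-β-iodoenal should form without alkene isomerisation.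

Step 3
Reactants: 4 (2Z)-3-iodobut-2-enal
Product: 5 (3R,4Z)-5-iodohexa-1,4-dien-3-ol
Conditions: Zn(CH=CH2)2, (+)-MIB [(2R)-3-exo-morpholinoisoborneol] (10 mol%), toluene, −20 to 0 °C; aq. NH4Cl
Reagents that add atoms: divinylzinc, C=C[Zn]C=C
Why: amino alcohol-catalysed asymmetric alkenylzinc addition to an aldehyde; the ligand enantiomer is chosen so that vinyl is delivered to the Re face of the aldehyde, which sets the future C6 carbinol centre as (R).

Step 4
Reactants: 5 (3R,4Z)-5-iodohexa-1,4-dien-3-ol; 6 2-(bromomethyl)prop-2-enoic acid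
Product: 7 (3R,4Z)-5-iodohexa-1,4-dien-3-yl 2-(bromomethyl)prop-2-enoate
Conditions: DCC, DMAP (5 mol%), CH2Cl2, 0 °C
Reagents that add atoms: none
Why: Steglich esterification acylates the secondary bis-allylic alcohol with retention at the carbinol carbon, and the low temperature and catalytic DMAP should spare the allylic bromide.

Step 5
Reactants: 7 (3R,4Z)-5-iodohexa-1,4-dien-3-yl 2-(bromomethyl)prop-2-enoate
Product: 8 (5R)-3-(bromomethyl)-5-[(1Z)-2-iodoprop-1-en-1-yl]furan-2(5H)-one
Conditions: second-generation Grubbs catalyst (H2IMes)(PCy3)Cl2Ru=CHPh (5 mol%), toluene (0.01 M), 80 °C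
Reagents that add atoms: none
Why: ring-closing metathesis between the terminal vinyl group and the 1,1-disubstituted acrylate closes the butenolide with loss of ethene; the trisubstituted iodoalkene is inert and the stereocentre is not touched.

Step 6
Reactants: 9 ethyl 2-(2-methyl-1,3-dioxolan-2-yl)acetate
Product: 10 2-(2-methyl-1,3-dioxolan-2-yl)acetaldehyde
Conditions: i-Bu2AlH, CH2Cl2, −78 °C; aq. potassium sodium tartrate
Reagents that add atoms: none
Why: partial reduction of the ester with i-Bu2AlH at low temperature stops at the aluminium hemiacetal, which releases the aldehyde on work-up.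

Step 7
Reactants: 8 (5R)-3-(bromomethyl)-5-[(1Z)-2-iodoprop-1-en-1-yl]furan-2(5H)-one; 10 2-(2-methyl-1,3-dioxolan-2-yl)acetaldehyde
Product: 11 (4S,5R)-4-[(1R)-1-hydroxy-2-(2-methyl-1,3-dioxolan-2-yl)ethyl]-5-[(1Z)-2-iodoprop-1-en-1-yl]-3-methylidenedihydrofuran-2(3H)-one
Conditions: CrCl2 (3 equiv, nickel-free), THF, 0 °C to rt, 10 present from the start
Reagents that add atoms: none
Why: Nozaki–Hiyama-type allylation in which the allylchromium species made from 8 and divalent chromium adds through its γ-carbon C7 in a chair Zimmerman–Traxler transition state; attack anti to the C6 side chain should give the 6,7-trans lactone, and the ring-locked (E)-type geometry of the allyl unit should give the anti C7/C8 relationship, that is (7S,8R).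

Step 8
Reactants: 11 the hydroxy lactone of step 7
Product: 12 (4R,5R)-4-[(1R)-1-{[tert-butyl(dimethyl)silyl]oxy}-2-(2-methyl-1,3-dioxolan-2-yl)ethyl]-5-[(1Z)-2-iodoprop-1-en-1-yl]-3-methylidenedihydrofuran-2(3H)-one
Conditions: TBSOTf, 2,6-lutidine, CH2Cl2, −78 °C
Reagents that add atoms: tert-butyldimethylsilyl triflate, CC(C)(C)[Si](C)(C)OS(=O)(=O)C(F)(F)F
Why: silylation of the hindered secondary alcohol at low temperature caps C8–OH before it can translactonise and leaves the dioxolane intact.

Step 9
Reactants: 12 the TBS ether of step 8; 13 3,3-diethoxyprop-1-yne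
Product: 14 (4R,5S)-4-[(1R)-1-{[tert-butyl(dimethyl)silyl]oxy}-2-(2-methyl-1,3-dioxolan-2-yl)ethyl]-5-[(1Z)-5,5-diethoxy-2-methylpent-1-en-3-yn-1-yl]-3-methylidenedihydrofuran-2(3H)-one
Conditions: Pd(PPh3)2Cl2 (5 mol%), CuI (10 mol%), Et3N, THF, rt
Reagents that add atoms: none
Why: Sonogashira coupling of the vinyl iodide proceeds with retention of the (Z) geometry and installs C1–C3 with C1 already at the aldehyde oxidation level.

Step 10
Reactants: 14 the enyne bis-acetal of step 9
Product: 15 (4Z)-5-[(2S,3R)-3-[(1R)-1-{[tert-butyl(dimethyl)silyl]oxy}-3-oxobutyl]-4-methylidene-5-oxooxolan-2-yl]-4-methylpent-4-en-2-ynal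
Conditions: Amberlyst-15, acetone/H2O (10:1), rt; used at once
Reagents that add atoms: water, O
Why: acid-catalysed acetal hydrolysis should cleave both the dioxolane and the propargylic diethyl acetal while the hindered secondary silyl ether survives, giving the C10 methyl ketone and the C1 ynal in one operation.

Step 11
Reactants: 15 the keto-ynal of step 10
Product: 17 (6S,7R,8R,10R)-8-{[tert-butyl(dimethyl)silyl]oxy}-1-oxo-3,10-epoxygermacra-2,4Z,11(13)-trien-12,6-olide, via ten-membered hydroxy ynone 16 (not isolated)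
Conditions: (5aR,10bS)-2-(pentafluorophenyl)-5a,10b-dihydro-4H,6H-indeno[2,1-b][1,2,4]triazolo[4,3-d][1,4]oxazin-2-ium tetrafluoroborate (20 mol%), i-Pr2NEt (20 mol%), 4 Å MS, toluene, slow addition of 15 to 0.002 M, 25 to 40 °C
Reagents that add atoms: none
Why: Proposed new method: the triazolylidene adds to the ynal carbon C1 and proton transfer gives the alkynyl Breslow intermediate, whose acyl-anion carbon C1 attacks the C10 methyl ketone (crossed aldehyde–ketone benzoin, 10-exo-trig, closing the ten-membered carbocycle); after release of the carbene, the tertiary C10 hydroxyl of 16 adds to C3 of the strained ynone (5-endo-dig oxa-Michael, closing the furan-3(2H)-one). The closest known reaction types are the carbene-catalysed intramolecular aldehyde–ketone benzoin to five- and six-membered rings, the intermolecular carbene-catalysed benzoin/oxa-Michael annulation of ynals with activated ketones to furan-3(2H)-ones, and the cyclisation of α'-hydroxy ynones to furan-3(2H)-ones; new here are the unactivated ketone and the ring size. The benzoin step is reversible, and the irreversible, strain-releasing oxa-Michael closure should drain the equilibrium toward 17. The only new stereocentre, C10, is set in the C–C bond formation by catalyst control: the aminoindanol backbone is meant to direct C1 to the Si face of the ketone (O > C9 > C14), the trans-lactone and the C8 silyloxy group restrict the macrocyclic transition state, and the catalyst enantiomer has to be matched to this substrate bias. The step needs acyl-anion reactivity at C1 over redox isomerisation of the ynal through γ-protonation, which the electron-poor N-pentafluorophenyl carbene and dry, aprotic toluene should secure; it also needs ring closure over dimerisation, which high dilution and the (Z)-C4=C5 enyne and trans-lactone should secure. The silyl ether at C8 is there to prevent β-elimination of the β-oxygenated ketone.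

Step 12
Reactants: 17 the silyl-protected tricycle of step 11
Product: 18 (6S,7S,8R,10R)-8-hydroxy-1-oxo-3,10-epoxygermacra-2,4Z,11(13)-trien-12,6-olide
Conditions: HF·pyridine, pyridine, THF, 0 °C to rt
Reagents that add atoms: none
Why: buffered fluoride desilylation removes the TBS group without touching the vinylogous ester of the furanone or the methylene lactone.

Step 13
Reactants: 19 tert-butyl prop-2-enoate; 20 acetaldehyde
Product: 21 tert-butyl 3-hydroxy-2-methylidenebutanoate (racemic)
Conditions: DABCO (1 equiv), 1,4-dioxane/H2O (1:1), rt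
Reagents that add atoms: none
Why: Morita–Baylis–Hillman reaction of the acrylate with acetaldehyde; the stereocentre is lost in the next step, so the racemate suffices.

Step 14
Reactants: 21 tert-butyl 3-hydroxy-2-methylidenebutanoate
Product: 23 tert-butyl (2E)-2-(acetoxymethyl)but-2-enoate, via secondary acetate 22 (not isolated)
Conditions: Ac2O, Et3N, DMAP (cat.), CH2Cl2, 0 °C; then DABCO (20 mol%), THF, 60 °C
Reagents that add atoms: acetic anhydride, CC(=O)OC(C)=O
Why: acetylation followed by DABCO-catalysed SN2'–SN2' 1,3-transposition of the acetate should give the thermodynamically favoured trisubstituted enoate with the β-methyl trans to the ester, which is the (E) isomer required.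

Step 15
Reactants: 23 tert-butyl (2E)-2-(acetoxymethyl)but-2-enoate
Product: 24 (2E)-2-(acetoxymethyl)but-2-enoic acid
Conditions: CF3CO2H/CH2Cl2 (1:4), 0 °C to rt
Reagents that add atoms: none
Why: acidolysis of the tert-butyl ester frees the acid without touching the allylic acetate.

Step 16
Reactants: 18 the C8 alcohol of step 12; 24 (2E)-2-(acetoxymethyl)but-2-enoic acid
Product: 25 CNP0176571.1 (target)
Conditions: DCC, DMAP, CH2Cl2, 0 °C to rt
Reagents that add atoms: none
Why: Steglich esterification of the C8 alcohol with retention at C8; the acid already has the thermodynamic alkene geometry, so DMAP-induced isomerisation is not a concern.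

**Compound list**

1 | but-2-yn-1-ol | CC#CCO | starting material
2 | sodium 2,2-bis(2-methoxyethoxy)-3-methyl-2,5-dihydro-1,2-oxaluminol-2-uide (alkenylalanate, not isolated) | [Na+].CC1=CCO[Al-]1(OCCOC)OCCOC | intermediate
3 | (2Z)-3-iodobut-2-en-1-ol | C/C(I)=C/CO | intermediate
4 | (2Z)-3-iodobut-2-enal | C/C(I)=C/C=O | intermediate
5 | (3R,4Z)-5-iodohexa-1,4-dien-3-ol | C=C[C@@H](O)/C=C(/C)I | intermediate
6 | 2-(bromomethyl)prop-2-enoic acid | C=C(CBr)C(=O)O | starting material
7 | (3R,4Z)-5-iodohexa-1,4-dien-3-yl 2-(bromomethyl)prop-2-enoate | C=C[C@@H](OC(=O)C(=C)CBr)/C=C(/C)I | intermediate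
8 | (5R)-3-(bromomethyl)-5-[(1Z)-2-iodoprop-1-en-1-yl]furan-2(5H)-one | BrCC1=C[C@H](/C=C(/C)I)OC1=O | intermediate
9 | ethyl 2-(2-methyl-1,3-dioxolan-2-yl)acetate | CCOC(=O)CC1(C)OCCO1 | starting material
10 | 2-(2-methyl-1,3-dioxolan-2-yl)acetaldehyde | O=CCC1(C)OCCO1 | intermediate
11 | (4S,5R)-4-[(1R)-1-hydroxy-2-(2-methyl-1,3-dioxolan-2-yl)ethyl]-5-[(1Z)-2-iodoprop-1-en-1-yl]-3-methylidenedihydrofuran-2(3H)-one | C=C1C(=O)O[C@@H](/C=C(/C)I)[C@@H]1[C@@H](CC2(C)OCCO2)O | intermediate
12 | (4R,5R)-4-[(1R)-1-{[tert-butyl(dimethyl)silyl]oxy}-2-(2-methyl-1,3-dioxolan-2-yl)ethyl]-5-[(1Z)-2-iodoprop-1-en-1-yl]-3-methylidenedihydrofuran-2(3H)-one | C=C1C(=O)O[C@@H](/C=C(/C)I)[C@@H]1[C@@H](CC2(C)OCCO2)O[Si](C)(C)C(C)(C)C | intermediate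
13 | 3,3-diethoxyprop-1-yne | C#CC(OCC)OCC | starting material
14 | (4R,5S)-4-[(1R)-1-{[tert-butyl(dimethyl)silyl]oxy}-2-(2-methyl-1,3-dioxolan-2-yl)ethyl]-5-[(1Z)-5,5-diethoxy-2-methylpent-1-en-3-yn-1-yl]-3-methylidenedihydrofuran-2(3H)-one | C=C1C(=O)O[C@@H](/C=C(/C)C#CC(OCC)OCC)[C@@H]1[C@@H](CC2(C)OCCO2)O[Si](C)(C)C(C)(C)C | intermediate
15 | (4Z)-5-[(2S,3R)-3-[(1R)-1-{[tert-butyl(dimethyl)silyl]oxy}-3-oxobutyl]-4-methylidene-5-oxooxolan-2-yl]-4-methylpent-4-en-2-ynal | C=C1C(=O)O[C@@H](/C=C(/C)C#CC=O)[C@@H]1[C@@H](CC(C)=O)O[Si](C)(C)C(C)(C)C | intermediate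
16 | (6S,7R,8R,10R)-8-{[tert-butyl(dimethyl)silyl]oxy}-10-hydroxy-1-oxogermacra-4Z,11(13)-dien-2-yn-12,6-olide (ten-membered hydroxy ynone, not isolated) | C=C1C(=O)O[C@H]2/C=C(/C)C#CC(=O)[C@](C)(O)C[C@@H](O[Si](C)(C)C(C)(C)C)[C@H]12 | intermediate
17 | (6S,7R,8R,10R)-8-{[tert-butyl(dimethyl)silyl]oxy}-1-oxo-3,10-epoxygermacra-2,4Z,11(13)-trien-12,6-olide | C=C1C(=O)O[C@H]2/C=C(/C)C3=CC(=O)[C@@](C)(C[C@@H](O[Si](C)(C)C(C)(C)C)[C@H]12)O3 | intermediate
18 | (6S,7S,8R,10R)-8-hydroxy-1-oxo-3,10-epoxygermacra-2,4Z,11(13)-trien-12,6-olide | C=C1C(=O)O[C@H]2/C=C(/C)C3=CC(=O)[C@@](C)(C[C@@H](O)[C@H]12)O3 | intermediate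
19 | tert-butyl prop-2-enoate | C=CC(=O)OC(C)(C)C | starting material
20 | acetaldehyde | CC=O | starting material
21 | tert-butyl 3-hydroxy-2-methylidenebutanoate (racemic) | CC(O)C(=C)C(=O)OC(C)(C)C | intermediate
22 | tert-butyl 3-acetoxy-2-methylidenebutanoate (racemic, not isolated) | CC(OC(C)=O)C(=C)C(=O)OC(C)(C)C | intermediate
23 | tert-butyl (2E)-2-(acetoxymethyl)but-2-enoate | CC(C)(C)OC(=O)/C(=C/C)COC(C)=O | intermediate
24 | (2E)-2-(acetoxymethyl)but-2-enoic acid | OC(=O)/C(=C/C)COC(C)=O | intermediate
25 | CNP0176571.1, (6S,7S,8R,10R)-8-{[(2E)-2-(acetoxymethyl)but-2-enoyl]oxy}-1-oxo-3,10-epoxygermacra-2,4Z,11(13)-trien-12,6-olide | C=C1C(=O)O[C@H]2/C=C(/C)C3=CC(=O)[C@@](C)(C[C@@H](OC(=O)/C(=C/C)COC(C)=O)[C@H]12)O3 | target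

**Step count and risks**

Total step count: 16. Longest linear sequence: 12 steps (steps 1–5, 7–12 and 16, from but-2-yn-1-ol).

Steps most likely to fail:

Step 11 (proposed new method). What may go wrong: redox isomerisation of the ynal through γ-protonation of the carbene adduct, or intermolecular self-condensation, may outrun the ten-membered benzoin closure, and facial selectivity at the ketone may be poor. The fallback uses known reactions and makes the two bonds in separate operations; it sets out from 12 and comes back at 17. Hydrolysis of the dioxolane (pyridinium tosylate, wet acetone) gives methyl ketone F1. Addition of HC≡CMgBr with CeCl3 (THF, −78 °C) to the ketone gives tertiary propargylic alcohol F2, whose C10 epimer would have to be removed if 1,3-induction from the C8 silyloxy group is weak. A carbonylative Sonogashira macrocyclisation (Pd(PPh3)2Cl2, Et3N, CO at 1 atm, high dilution) joins the vinyl iodide, CO and the terminal alkyne to ten-membered 4-hydroxy-2-ynone F3. Hydrative cyclisation of this hydroxy ynone (Hg(OTf)2 or AuCl3 as catalyst, wet MeCN), the classical entry to furan-3(2H)-ones, gives 17.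

Step 7. What may go wrong: erosion of the anti C7/C8 relationship if the allyl transfer leaves the chair pathway, or reductive ring-opening of the allylchromium species before it meets the aldehyde. The fallback corrects the carbinol centre by inversion instead of relying on the allylation; it sets out from 8 and 10 and comes back at 11. If the allylation delivers mainly C8-epimeric alcohol F4, a Mitsunobu reaction with chloroacetic acid (PPh3, diisopropyl azodicarboxylate, toluene, 0 °C) inverts C8 and gives chloroacetate F5. Thiourea (NaHCO3, EtOH, rt) then removes the chloroacetyl group and gives 11.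

Step 10. What may go wrong: loss of the silyl ether or acid-induced β-elimination of the silyloxy ketone while the deactivated propargylic acetal is being hydrolysed, and decomposition of the ynal in acid. The fallback releases the ynal by oxidation under neutral conditions; it sets out from 12 and comes back at 15. Sonogashira coupling of 12 with prop-2-yn-1-ol (Pd(PPh3)2Cl2, CuI, Et3N) gives propargylic alcohol F6. Pyridinium tosylate in wet acetone removes only the dioxolane and gives hydroxy ketone F7. MnO2 (CH2Cl2, rt) oxidises the propargylic alcohol to 15.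

**Further compounds**

F1 | step 11 | (4R,5R)-4-[(1R)-1-{[tert-butyl(dimethyl)silyl]oxy}-3-oxobutyl]-5-[(1Z)-2-iodoprop-1-en-1-yl]-3-methylidenedihydrofuran-2(3H)-one | C=C1C(=O)O[C@@H](/C=C(/C)I)[C@@H]1[C@@H](CC(C)=O)O[Si](C)(C)C(C)(C)C
F2 | step 11 | (4R,5R)-4-[(1R,3R)-1-{[tert-butyl(dimethyl)silyl]oxy}-3-hydroxy-3-methylpent-4-yn-1-yl]-5-[(1Z)-2-iodoprop-1-en-1-yl]-3-methylidenedihydrofuran-2(3H)-one | C=C1C(=O)O[C@@H](/C=C(/C)I)[C@@H]1[C@@H](C[C@@](C)(O)C#C)O[Si](C)(C)C(C)(C)C
F3 | step 11 | (6S,7R,8R,10R)-8-{[tert-butyl(dimethyl)silyl]oxy}-10-hydroxy-3-oxogermacra-4Z,11(13)-dien-1-yn-12,6-olide | C=C1C(=O)O[C@H]2/C=C(/C)C(=O)C#C[C@](C)(O)C[C@@H](O[Si](C)(C)C(C)(C)C)[C@H]12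
F4 | step 7 | (4S,5R)-4-[(1S)-1-hydroxy-2-(2-methyl-1,3-dioxolan-2-yl)ethyl]-5-[(1Z)-2-iodoprop-1-en-1-yl]-3-methylidenedihydrofuran-2(3H)-one | C=C1C(=O)O[C@@H](/C=C(/C)I)[C@@H]1[C@H](CC2(C)OCCO2)O
F5 | step 7 | (1R)-1-[(2R,3S)-2-[(1Z)-2-iodoprop-1-en-1-yl]-4-methylidene-5-oxooxolan-3-yl]-2-(2-methyl-1,3-dioxolan-2-yl)ethyl chloroacetate | C=C1C(=O)O[C@@H](/C=C(/C)I)[C@@H]1[C@@H](CC2(C)OCCO2)OC(=O)CCl
F6 | step 10 | (4R,5S)-4-[(1R)-1-{[tert-butyl(dimethyl)silyl]oxy}-2-(2-methyl-1,3-dioxolan-2-yl)ethyl]-5-[(1Z)-5-hydroxy-2-methylpent-1-en-3-yn-1-yl]-3-methylidenedihydrofuran-2(3H)-one | C=C1C(=O)O[C@@H](/C=C(/C)C#CCO)[C@@H]1[C@@H](CC2(C)OCCO2)O[Si](C)(C)C(C)(C)C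
F7 | step 10 | (4R,5S)-4-[(1R)-1-{[tert-butyl(dimethyl)silyl]oxy}-3-oxobutyl]-5-[(1Z)-5-hydroxy-2-methylpent-1-en-3-yn-1-yl]-3-methylidenedihydrofuran-2(3H)-one | C=C1C(=O)O[C@@H](/C=C(/C)C#CCO)[C@@H]1[C@@H](CC(C)=O)O[Si](C)(C)C(C)(C)C
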